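## The problem

The target **17** is a single benzene ring (ring A) with a fully oxygenated three-carbon side chain, so no ring has to be built and the task is chain assembly around one stereocentre. Ring A is numbered from the carbon that bears the side chain (C1), with the methoxy group on C2, the methyl group on C4 and the free phenol on C5; C8 is the tertiary benzylic carbinol, C9 the CH2 of the tiglate and C10 the CH2 of the acetate. C8 is the only stereocentre, (R), and it is stereogenic only because its two CH2O arms carry different acyl groups. No second stereocentre can relay to it, so the configuration must come from outside, and the two arms must be distinguishable from the moment C8 is made. Any intermediate with one acyl or silyl group on the O9/O10 pair and a free hydroxyl on the other can racemise by a shift of that group, directly or through O8, which excludes strongly basic steps late in the route. The tiglate is a conjugated trisubstituted alkene ester, the acetate is base- and hydride-labile, the ring is a hydroquinone monomethyl ether that DDQ, Ce(NH4)2(NO3)6 or ozone would take to a quinone, and the C8–O bond is tertiary and benzylic on an electron-rich ring, so hydrogenation, strong oxidants and strong acid are excluded. The enabling feature is that C8 carries aryl carbon C1, a hydroxyl and two oxidised one-carbon units: with C9 at the ester level, C8 is the ketone carbon of a 3-oxypyruvate, the C1–C8 bond can be made by an aryl nucleophile, and the C9 ester is the seat for a chiral auxiliary whose reductive removal leaves C9 and C10 already differentiated.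

## Retrosynthesis

**O–Si bond at the C5 phenol (17 from 16).** The phenol is released last. It must stay masked through Grignard formation, hydride reduction and both acylations, where a free phenol would be metalated or acylated. A silyl ether is preferred to a benzyl-type ether because its removal needs neither hydrogen (tiglate alkene, benzylic C8–O) nor an oxidant (hydroquinone ring). The forward step has only to cleave an aryl O–Si bond without moving either ester.

**Acyl C–O bonds at O10 and O9 (16 from 15, 15 from 14, 14 from 12 and 13).** The acetate is cut before the tiglate. In the forward direction the tiglate therefore goes on first, onto the only free primary hydroxyl of diol **12**, and the acetate follows as soon as O10 is unmasked. This order places the less migration-prone acyl group (conjugated, α-branched) on the intermediate that must survive with a free neighbouring hydroxyl. The precursor **12** has both arms at the alcohol level and already distinct (O9–H, O10–Si). The forward steps need primary-over-tertiary acylation and removal of an alkyl silyl ether beside an aryl one.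

**Oxidation level of C9 and the auxiliary ester bond (12 from 11).** No skeletal bond is cut; C9 is raised to an ester. This turns the pseudo-symmetric 2-arylglycerol into an α-hydroxy ester whose two arms differ in oxidation state, and it gives the auxiliary a place to sit. The forward reaction is a hydride reduction that must leave both silyl ethers where they are and return the auxiliary alcohol **5**.

**C1–C8 bond (11 from 4 and 10).** This is the strategic cut.
- Cutting C8–C9 or C8–C10 instead would require a hydroxymethyl anion synthon added to an aryl ketone.
- Cutting C8–O8 would require enantioface-selective oxidation of a 1,1-disubstituted alkene whose two substituents on the far carbon are both CH2O groups or an ortho-substituted aryl group, which is a weak basis for selectivity.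
- Cutting C1–C8 divides the molecule into its two natural halves, the whole of ring A as Grignard reagent **4** and the whole side chain as keto ester **10**, and forms the stereocentre in the same event.

The forward reaction must add to the ketone and not the ester, and must add to one face. The two C8 epimers are diastereomers and separable, and either one can be taken to **17** by choosing the order of the two acylations.

**Keto ester 10 (from 9, 8, 7, and from 5 and 6).** The C2 carbonyl comes from oxidation of secondary alcohol **9**, the O–Si bond from selective primary silylation of diol **8**, the two C–O bonds from dihydroxylation of acrylate **7**, and the ester bond from acylation of **5** with **6**. Each precursor is simpler by one functional group, and the sequence starts from a three-carbon acid chloride. The C2 configuration of **8** and **9** is irrelevant because it is oxidised away.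

**Grignard reagent 4 (from 3, 2 and 1).** The C–Mg bond comes from aryl bromide **3**, the C–Br bond from bromination of silyl ether **2**, and the O–Si bond from phenol **1**, which already has the complete substitution pattern of ring A apart from the side chain. The bromination must go ortho to the methoxy group and para to the methyl group.

## Roads not taken

**Alternative 1: Dötz benzannulation.**
- Cut and key step: the cut runs through ring A. Bonds C2–C3, C4–C5 and C5–C6 form together when the pentacarbonylchromium alkenyl(methoxy)carbene complex A1, (CO)5Cr=C(OMe)C(=CH2)R with the protected side chain R on its α-carbon, takes up propyne A2 and one CO ligand and closes to the phenol A3.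
- Merits: the regiochemistry of the benzannulation puts the methyl group next to the new phenol and the methoxy group para to it. That is exactly the pattern of ring A, with the two oxygens differentiated from the start.
- Weak points: ring A is the cheap part of this target, since **1** already carries the pattern. The reaction uses stoichiometric zerovalent chromium. The quaternary C8 centre must be made enantioselectively before A1 is assembled, so the key step solves none of the stereochemical problem. The PMB ether of A3 would have to be removed oxidatively beside a hydroquinone monoether, and the free phenol of A3 would have to be masked again before any acylation.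
- Comparison: its one real advantage is regiochemical certainty on the ring, where the chosen plan relies on a directed bromination (step 2, with a fallback). Against this the chosen plan is much shorter and creates C8 in its key step.

**Alternative 2: desymmetrising tigloylation of a prochiral 2-arylglycerol.**
- Cut and key step: the cut is the acyl C–O bond at O9. The prochiral triol A5, reachable in two steps from Grignard reagent **4** and the ketone A4, would be monoacylated with **13** under Cu(OTf)2 and a chiral phenyl-substituted bis(oxazoline) ligand. The product is the monotiglate A6, identical with **15**.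
- Merits: this is the shortest road, roughly eight operations against thirteen. Chirality is catalytic, there is no auxiliary, no change of oxidation state and no silyl group on C10. In step economy it is clearly better than the chosen plan.
- Weak points: monoacylation by divalent copper–bis(oxazoline) catalysts rests on aroyl-type chlorides and diol substrates that chelate well. A conjugated, α-branched acyl chloride and a triol with an ortho-substituted aryl group on the carbinol carbon are both outside that range. The product is one of two enantiomers, so a shortfall in selectivity cannot be corrected by chromatography. A6 is also the migration-prone diol monoester, formed here in the presence of base, where every acyl shift is racemisation.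
- Comparison: the chosen plan sets against the brevity of this road a predictable sense of induction, C8 epimers that are diastereomers and separable, the use of both epimers, and no dependence on an untested acyl donor in an enantioselective step.

**Alternative 3: allylic selenoxide [2,3]-rearrangement.**
- Cut and key step: the cut is the C8–O8 bond. Oxidation of the secondary allylic phenyl selenide A7 at selenium with H2O2 triggers the [2,3]-shift. Oxygen is delivered to C8 on the face that selenium leaves and the alkene moves out into an (E)-propenyl group, giving the carbinol A8 after cleavage of the O–Se bond.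
- Merits: the shift is concerted and suprafacial, so chirality transfer into a tertiary allylic alcohol is dependable, and the conditions are mild.
- Weak points: A7 needs a geometrically pure trisubstituted alkene with the aryl group cis to the selenium-bearing carbon, and a configurationally defined C–Se centre that can erode by 1,3-shifts. A stereocentre therefore has to be made in order to make C8. The propenyl group of A8 must afterwards be cleaved to the C9 aldehyde and reduced, and ozone or other strong oxidants would compete for the electron-rich ring A.
- Comparison: this road avoids a stoichiometric auxiliary, but the auxiliary of the chosen plan is recovered in step 9. In length, in the number of stereo-defining operations and in compatibility with ring A the chosen plan is better.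

Key step: step 8

Assumption: C8 of the target is read from the SMILES as (R). The sense of induction is taken to be that established for Grignard additions to 8-phenylmenthyl glyoxylate and pyruvate, attack on the si face of the chelated ketone, which gives (2R)-**11**. "8-Phenylmenthyl" denotes the (1R,2S,5R)-5-methyl-2-(2-phenylpropan-2-yl)cyclohexyl group of **5**.

## Route

Step 1
Reactants: 1 4-methoxy-2-methylphenol
Product: 2 triisopropyl(4-methoxy-2-methylphenoxy)silane
Conditions: TIPSCl, imidazole, DMF, rt
Reagents that add atoms: chlorotriisopropylsilane, CC(C)[Si](Cl)(C(C)C)C(C)C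
Why: Standard silylation of a phenol with a silyl chloride and imidazole; the triisopropylsilyl ether should survive Grignard formation, LiAlH4 and mild acid and fall to buffered fluoride at the end.

Step 2
Reactants: 2 triisopropyl(4-methoxy-2-methylphenoxy)silane
Product: 3 (5-bromo-4-methoxy-2-methylphenoxy)triisopropylsilane
Conditions: NBS, MeCN, 0 °C to rt, dark
Reagents that add atoms: N-bromosuccinimide, O=C1CCC(=O)N1Br
Why: Electrophilic aromatic bromination; the position ortho to the methoxy group and para to the methyl group is doubly activated, the position between methyl and methoxy is flanked on both sides, and the position beside the bulky, weakly donating silyloxy group is the least activated.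

Step 3
Reactants: 3 (5-bromo-4-methoxy-2-methylphenoxy)triisopropylsilane
Product: 4 [2-methoxy-4-methyl-5-(triisopropylsilyloxy)phenyl]magnesium bromide (titrated THF solution, used directly)
Conditions: Mg turnings, I2 (cat.), THF, 25 to 50 °C
Reagents that add atoms: magnesium, [Mg]
Why: Grignard reagent formation by insertion of magnesium into the aryl–bromine bond; methyl and silyl aryl ethers are inert under these conditions.

Step 4
Reactants: 5 (−)-8-phenylmenthol; 6 acryloyl chloride
Product: 7 8-phenylmenthyl acrylate
Conditions: Et3N, DMAP (cat.), CH2Cl2, 0 °C
Reagents that add atoms: none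
Why: DMAP-catalysed O-acylation of a hindered secondary alcohol with an acid chloride; the stereocentres of the auxiliary are not involved.

Step 5
Reactants: 7 8-phenylmenthyl acrylate
Product: 8 8-phenylmenthyl 2,3-dihydroxypropanoate (both C2 epimers)
Conditions: OsO4 (cat.), NMO, acetone/H2O, rt
Reagents that add atoms: N-methylmorpholine N-oxide, C[N+]1([O-])CCOCC1; water, O
Why: Upjohn dihydroxylation of the acrylate double bond; the C2 configuration need not be controlled because C2 becomes the ketone carbon in step 7.

Step 6
Reactants: 8 8-phenylmenthyl 2,3-dihydroxypropanoate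
Product: 9 8-phenylmenthyl 3-(tert-butyldimethylsilyloxy)-2-hydroxypropanoate (both C2 epimers)
Conditions: TBSCl, imidazole, CH2Cl2, 0 °C
Reagents that add atoms: tert-butylchlorodimethylsilane, CC(C)(C)[Si](C)(C)Cl
Why: Selective silylation of the primary hydroxyl; the secondary hydroxyl α to the ester is more hindered and less nucleophilic.

Step 7
Reactants: 9 8-phenylmenthyl 3-(tert-butyldimethylsilyloxy)-2-hydroxypropanoate
Product: 10 8-phenylmenthyl 3-(tert-butyldimethylsilyloxy)-2-oxopropanoate
Conditions: Dess–Martin periodinane, CH2Cl2, 0 °C to rt
Reagents that add atoms: none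
Why: Dess–Martin oxidation of an α-hydroxy ester to the α-keto ester under nearly neutral conditions that leave the silyl ether in place; both C2 epimers converge on one compound.

Step 8
Reactants: 4 [2-methoxy-4-methyl-5-(triisopropylsilyloxy)phenyl]magnesium bromide; 10 8-phenylmenthyl 3-(tert-butyldimethylsilyloxy)-2-oxopropanoate
Product: 11 8-phenylmenthyl (2R)-3-(tert-butyldimethylsilyloxy)-2-hydroxy-2-[2-methoxy-4-methyl-5-(triisopropylsilyloxy)phenyl]propanoate
Conditions: 4 (THF) added to 10, Et2O/THF, −78 °C; then sat. aq. NH4Cl
Reagents that add atoms: none
Why: Nucleophilic 1,2-addition of the aryl Grignard reagent to the ketone carbonyl of the α-keto ester, the reaction type long used for chelation-controlled Grignard additions to 8-phenylmenthyl glyoxylate and pyruvate. Magnesium bridges the two carbonyl oxygens of 10 and holds them syn-coplanar, the ester adopts its usual s-cis form with the carbinol C–H of the auxiliary eclipsing the ester carbonyl, and the phenyl ring of the 2-phenylpropan-2-yl group then lies over the re face of the ketone. The aryl group should therefore enter on the open si face (O > CO2R > CH2OSi), which forms the C1–C8 bond and sets C8 as (R); no ring is closed. Three selectivities are needed: ketone over ester (the ketone is the more electrophilic carbonyl and the ester is shielded by the auxiliary), the dicarbonyl chelate over a chelate through O10 (the tert-butyldimethylsilyl ether is a bulky, weakly basic donor), and addition over enolisation at C10 (aryl Grignard reagents are weak bases at −78 °C). The two C8 epimers are diastereomers and separable on silica, so the material carried forward should be stereochemically homogeneous.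

Step 9
Reactants: 11 8-phenylmenthyl (2R)-3-(tert-butyldimethylsilyloxy)-2-hydroxy-2-[2-methoxy-4-methyl-5-(triisopropylsilyloxy)phenyl]propanoate
Product: 12 (2S)-3-(tert-butyldimethylsilyloxy)-2-[2-methoxy-4-methyl-5-(triisopropylsilyloxy)phenyl]propane-1,2-diol
Conditions: LiAlH4, Et2O, 0 °C; then Na2SO4·10H2O
Reagents that add atoms: none
Why: LiAlH4 reduction of the ester to the primary alcohol, assisted by the neighbouring alkoxide, releases the auxiliary alcohol 5 for reuse; C8 is not touched (the descriptor changes only because the priorities change), and low temperature with a covalent aluminium alkoxide should keep the O10 silyl group from migrating.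

Step 10
Reactants: 12 (2S)-3-(tert-butyldimethylsilyloxy)-2-[2-methoxy-4-methyl-5-(triisopropylsilyloxy)phenyl]propane-1,2-diol; 13 tigloyl chloride
Product: 14 (2S)-3-(tert-butyldimethylsilyloxy)-2-hydroxy-2-[2-methoxy-4-methyl-5-(triisopropylsilyloxy)phenyl]propyl (E)-2-methylbut-2-enoate
Conditions: pyridine, DMAP (cat.), CH2Cl2, 0 °C to rt
Reagents that add atoms: none
Why: DMAP-catalysed acylation with an acid chloride; only the primary C9 hydroxyl reacts because the tertiary benzylic hydroxyl is too hindered, and pyridine in place of a trialkylamine avoids vinylketene formation and deconjugation of the tigloyl unit.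

Step 11
Reactants: 14 (2S)-3-(tert-butyldimethylsilyloxy)-2-hydroxy-2-[2-methoxy-4-methyl-5-(triisopropylsilyloxy)phenyl]propyl (E)-2-methylbut-2-enoate
Product: 15 (2R)-2,3-dihydroxy-2-[2-methoxy-4-methyl-5-(triisopropylsilyloxy)phenyl]propyl (E)-2-methylbut-2-enoate
Conditions: CSA (cat.), MeOH/CH2Cl2, 0 °C; quench with Et3N
Reagents that add atoms: none
Why: Acid-catalysed methanolysis of a primary alkyl silyl ether; the aryl silyl ether is much less basic at oxygen and more hindered, so the phenol should stay protected, and catalytic acid at 0 °C with a basic quench limits acyl migration.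

Step 12
Reactants: 15 (2R)-2,3-dihydroxy-2-[2-methoxy-4-methyl-5-(triisopropylsilyloxy)phenyl]propyl (E)-2-methylbut-2-enoate
Product: 16 (2R)-3-acetoxy-2-hydroxy-2-[2-methoxy-4-methyl-5-(triisopropylsilyloxy)phenyl]propyl (E)-2-methylbut-2-enoate
Conditions: Ac2O, pyridine, CH2Cl2, 0 °C to rt
Reagents that add atoms: acetic anhydride, CC(=O)OC(C)=O
Why: Acetylation of the primary C10 hydroxyl with Ac2O and pyridine, carried out directly on crude 15 so that the two arms are fixed before any acyl shift; the tertiary hydroxyl does not react under these conditions.

Step 13
Reactants: 16 (2R)-3-acetoxy-2-hydroxy-2-[2-methoxy-4-methyl-5-(triisopropylsilyloxy)phenyl]propyl (E)-2-methylbut-2-enoate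
Product: 17 (2R)-3-acetoxy-2-hydroxy-2-(5-hydroxy-2-methoxy-4-methylphenyl)propyl (E)-2-methylbut-2-enoate
Conditions: TBAF, AcOH (1:1), THF, 0 °C
Reagents that add atoms: none
Why: Fluoride cleavage of an aryl silyl ether, fast at 0 °C because phenoxide is a good leaving group; the AcOH buffer should prevent base-induced migration or loss of the two esters.

## Compound list

1 | 4-methoxy-2-methylphenol | COc1ccc(O)c(C)c1 | starting material
2 | triisopropyl(4-methoxy-2-methylphenoxy)silane | COc1ccc(O[Si](C(C)C)(C(C)C)C(C)C)c(C)c1 | intermediate
3 | (5-bromo-4-methoxy-2-methylphenoxy)triisopropylsilane | COc1cc(C)c(O[Si](C(C)C)(C(C)C)C(C)C)cc1Br | intermediate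
4 | [2-methoxy-4-methyl-5-(triisopropylsilyloxy)phenyl]magnesium bromide | COc1cc(C)c(O[Si](C(C)C)(C(C)C)C(C)C)cc1[Mg]Br | intermediate
5 | (−)-8-phenylmenthol, (1R,2S,5R)-5-methyl-2-(2-phenylpropan-2-yl)cyclohexan-1-ol | CC(C)(c1ccccc1)[C@@H]1CC[C@@H](C)C[C@H]1O | starting material
6 | acryloyl chloride | C=CC(Cl)=O | starting material
7 | 8-phenylmenthyl acrylate, (1R,2S,5R)-5-methyl-2-(2-phenylpropan-2-yl)cyclohexyl prop-2-enoate | CC(C)(c1ccccc1)[C@@H]1CC[C@@H](C)C[C@H]1OC(=O)C=C | intermediate
8 | 8-phenylmenthyl 2,3-dihydroxypropanoate (both C2 epimers) | CC(C)(c1ccccc1)[C@@H]1CC[C@@H](C)C[C@H]1OC(=O)C(O)CO | intermediate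
9 | 8-phenylmenthyl 3-(tert-butyldimethylsilyloxy)-2-hydroxypropanoate (both C2 epimers) | CC(C)(c1ccccc1)[C@@H]1CC[C@@H](C)C[C@H]1OC(=O)C(O)CO[Si](C)(C)C(C)(C)C | intermediate
10 | 8-phenylmenthyl 3-(tert-butyldimethylsilyloxy)-2-oxopropanoate | CC(C)(c1ccccc1)[C@@H]1CC[C@@H](C)C[C@H]1OC(=O)C(=O)CO[Si](C)(C)C(C)(C)C | intermediate
11 | 8-phenylmenthyl (2R)-3-(tert-butyldimethylsilyloxy)-2-hydroxy-2-[2-methoxy-4-methyl-5-(triisopropylsilyloxy)phenyl]propanoate | CC(C)(c1ccccc1)[C@@H]1CC[C@@H](C)C[C@H]1OC(=O)[C@](O)(CO[Si](C)(C)C(C)(C)C)c1cc(O[Si](C(C)C)(C(C)C)C(C)C)c(C)cc1OC | intermediate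
12 | (2S)-3-(tert-butyldimethylsilyloxy)-2-[2-methoxy-4-methyl-5-(triisopropylsilyloxy)phenyl]propane-1,2-diol | OC[C@](O)(CO[Si](C)(C)C(C)(C)C)c1cc(O[Si](C(C)C)(C(C)C)C(C)C)c(C)cc1OC | intermediate
13 | tigloyl chloride, (E)-2-methylbut-2-enoyl chloride | C/C=C(\C)C(Cl)=O | starting material
14 | (2S)-3-(tert-butyldimethylsilyloxy)-2-hydroxy-2-[2-methoxy-4-methyl-5-(triisopropylsilyloxy)phenyl]propyl (E)-2-methylbut-2-enoate | C/C=C(\C)C(=O)OC[C@](O)(CO[Si](C)(C)C(C)(C)C)c1cc(O[Si](C(C)C)(C(C)C)C(C)C)c(C)cc1OC | intermediate
15 | (2R)-2,3-dihydroxy-2-[2-methoxy-4-methyl-5-(triisopropylsilyloxy)phenyl]propyl (E)-2-methylbut-2-enoate | C/C=C(\C)C(=O)OC[C@](O)(CO)c1cc(O[Si](C(C)C)(C(C)C)C(C)C)c(C)cc1OC | intermediate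
16 | (2R)-3-acetoxy-2-hydroxy-2-[2-methoxy-4-methyl-5-(triisopropylsilyloxy)phenyl]propyl (E)-2-methylbut-2-enoate | C/C=C(\C)C(=O)OC[C@](O)(COC(C)=O)c1cc(O[Si](C(C)C)(C(C)C)C(C)C)c(C)cc1OC | intermediate
17 | (2R)-3-acetoxy-2-hydroxy-2-(5-hydroxy-2-methoxy-4-methylphenyl)propyl (E)-2-methylbut-2-enoate | C/C=C(\C)C(=O)OC[C@](O)(COC(C)=O)c1cc(O)c(C)cc1OC | target

## Step count and risk

Total: 13 steps, counting the preparation of the Grignard solution as a step. Longest linear sequence: 10 steps (steps 4 to 13, from **5**).

**Step 8 (key step).** The most likely failure is loss or reversal of facial selectivity. It would arise if magnesium chelates the ketone oxygen with O10, or if the dicarbonyl unit reacts in its anti form, since either exposes the other face of the ketone. Enolisation at C10 would lower conversion. The fallback changes how the stereochemical problem is solved and uses both epimers. Setting out from **4** and **10**, the adducts are separated as diastereomers. The epimer 8-phenylmenthyl (2S)-3-(tert-butyldimethylsilyloxy)-2-hydroxy-2-[2-methoxy-4-methyl-5-(triisopropylsilyloxy)phenyl]propanoate F1 is reduced with LiAlH4 to the (2R)-diol F2, the enantiomer of **12**. Its free primary hydroxyl is acetylated with Ac2O and pyridine to give the acetate F3, and the silyl ether is removed with CSA in MeOH to give the diol monoacetate F4. Acylation of the liberated hydroxyl with **13** gives **16**, where the fallback rejoins the route. The acetyl group is more prone to shift than the tigloyl group, so this order is the weaker one and is held in reserve.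

**Step 9.** Under the basic conditions of the reduction the silyl group may migrate from O10 to O9 or O8 at the alkoxide stage. That scrambles the two arms and lowers the enantiomeric purity. Reduction of the hindered ester may also be slow. The fallback ties O8 and O10 together before the hydride step. Setting out from **11**, CSA in MeOH removes the alkyl silyl group to give the dihydroxy ester F5, and 2,2-dimethoxypropane with PPTS gives the dioxolane ester F6. LiAlH4 then gives the primary alcohol F7, in which nothing can migrate, and **13** with pyridine and DMAP gives the tiglate F8. Aqueous AcOH removes the acetonide and gives **15**, where the fallback rejoins the route.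

**Step 11.** Once O10 is free, acid may move the tigloyl group from O9 to O10, directly or through O8, which is racemisation. The aryl silyl ether may also be partly lost, and the benzylic C8–O bond may solvolyse if the acid is too strong. The fallback gives up the selective desilylation. Setting out from **14**, both silyl groups are removed together with TBAF buffered by AcOH at 0 °C to give the phenolic diol (2R)-2,3-dihydroxy-2-(5-hydroxy-2-methoxy-4-methylphenyl)propyl (E)-2-methylbut-2-enoate F9. Its aliphatic primary hydroxyl is then acetylated with vinyl acetate and Candida antarctica lipase B at neutrality; lipases acylate aliphatic hydroxyls and leave phenols and tertiary alcohols untouched. This gives **17** directly.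

**Step 2.** Bromination may go partly ortho to the silyloxy group, or traces of HBr may cleave the silyl ether and let the free phenol direct the halogen to the wrong position. The fallback replaces the silyl ether by a deactivating ester during the halogenation. Setting out from **1**, acetylation with Ac2O and pyridine gives 4-methoxy-2-methylphenyl acetate F10, in which only the methoxy group activates the ring. Bromination with NBS in MeCN gives 5-bromo-4-methoxy-2-methylphenyl acetate F11, methanolysis with K2CO3 in MeOH gives 5-bromo-4-methoxy-2-methylphenol F12, and silylation with TIPSCl and imidazole gives **3**, where the fallback rejoins the route.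

## Further compounds

F1 | step 8 | 8-phenylmenthyl (2S)-3-(tert-butyldimethylsilyloxy)-2-hydroxy-2-[2-methoxy-4-methyl-5-(triisopropylsilyloxy)phenyl]propanoate (C8 epimer of 11) | CC(C)(c1ccccc1)[C@@H]1CC[C@@H](C)C[C@H]1OC(=O)[C@@](O)(CO[Si](C)(C)C(C)(C)C)c1cc(O[Si](C(C)C)(C(C)C)C(C)C)c(C)cc1OC
F2 | step 8 | (2R)-3-(tert-butyldimethylsilyloxy)-2-[2-methoxy-4-methyl-5-(triisopropylsilyloxy)phenyl]propane-1,2-diol (enantiomer of 12) | OC[C@@](O)(CO[Si](C)(C)C(C)(C)C)c1cc(O[Si](C(C)C)(C(C)C)C(C)C)c(C)cc1OC
F3 | step 8 | (2R)-3-(tert-butyldimethylsilyloxy)-2-hydroxy-2-[2-methoxy-4-methyl-5-(triisopropylsilyloxy)phenyl]propyl acetate | CC(=O)OC[C@@](O)(CO[Si](C)(C)C(C)(C)C)c1cc(O[Si](C(C)C)(C(C)C)C(C)C)c(C)cc1OC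
F4 | step 8 | (2S)-2,3-dihydroxy-2-[2-methoxy-4-methyl-5-(triisopropylsilyloxy)phenyl]propyl acetate | CC(=O)OC[C@@](O)(CO)c1cc(O[Si](C(C)C)(C(C)C)C(C)C)c(C)cc1OC
F5 | step 9 | 8-phenylmenthyl (2R)-2,3-dihydroxy-2-[2-methoxy-4-methyl-5-(triisopropylsilyloxy)phenyl]propanoate | CC(C)(c1ccccc1)[C@@H]1CC[C@@H](C)C[C@H]1OC(=O)[C@](O)(CO)c1cc(O[Si](C(C)C)(C(C)C)C(C)C)c(C)cc1OC
F6 | step 9 | 8-phenylmenthyl (4R)-4-[2-methoxy-4-methyl-5-(triisopropylsilyloxy)phenyl]-2,2-dimethyl-1,3-dioxolane-4-carboxylate | CC(C)(c1ccccc1)[C@@H]1CC[C@@H](C)C[C@H]1OC(=O)[C@@]1(c2cc(O[Si](C(C)C)(C(C)C)C(C)C)c(C)cc2OC)COC(C)(C)O1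
F7 | step 9 | {(4S)-4-[2-methoxy-4-methyl-5-(triisopropylsilyloxy)phenyl]-2,2-dimethyl-1,3-dioxolan-4-yl}methanol | OC[C@@]1(c2cc(O[Si](C(C)C)(C(C)C)C(C)C)c(C)cc2OC)COC(C)(C)O1
F8 | step 9 | {(4R)-4-[2-methoxy-4-methyl-5-(triisopropylsilyloxy)phenyl]-2,2-dimethyl-1,3-dioxolan-4-yl}methyl (E)-2-methylbut-2-enoate | C/C=C(\C)C(=O)OC[C@@]1(c2cc(O[Si](C(C)C)(C(C)C)C(C)C)c(C)cc2OC)COC(C)(C)O1
F9 | step 11 | (2R)-2,3-dihydroxy-2-(5-hydroxy-2-methoxy-4-methylphenyl)propyl (E)-2-methylbut-2-enoate | C/C=C(\C)C(=O)OC[C@](O)(CO)c1cc(O)c(C)cc1OC
F10 | step 2 | 4-methoxy-2-methylphenyl acetate | COc1ccc(OC(C)=O)c(C)c1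
F11 | step 2 | 5-bromo-4-methoxy-2-methylphenyl acetate | COc1cc(C)c(OC(C)=O)cc1Br
F12 | step 2 | 5-bromo-4-methoxy-2-methylphenol | COc1cc(C)c(O)cc1Br
A1 | alternative 1 | pentacarbonyl(methoxy{1-[(4S)-4-[(4-methoxybenzyloxy)methyl]-2,2-dimethyl-1,3-dioxolan-4-yl]ethenyl}carbene)chromium, (CO)5Cr=C(OMe)C(=CH2)R | COC(=[Cr](=C=O)(=C=O)(=C=O)(=C=O)=C=O)C(=C)[C@]1(COCc2ccc(OC)cc2)COC(C)(C)O1
A2 | alternative 1 | propyne | CC#C
A3 | alternative 1 | 4-methoxy-5-{(4S)-4-[(4-methoxybenzyloxy)methyl]-2,2-dimethyl-1,3-dioxolan-4-yl}-2-methylphenol | COc1cc(C)c(O)cc1[C@]1(COCc2ccc(OC)cc2)COC(C)(C)O1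
A4 | alternative 2 | 2,2-dimethyl-1,3-dioxan-5-one | CC1(C)OCC(=O)CO1
A5 | alternative 2 | 2-[2-methoxy-4-methyl-5-(triisopropylsilyloxy)phenyl]propane-1,2,3-triol | OCC(O)(CO)c1cc(O[Si](C(C)C)(C(C)C)C(C)C)c(C)cc1OC
A6 | alternative 2 | (2R)-2,3-dihydroxy-2-[2-methoxy-4-methyl-5-(triisopropylsilyloxy)phenyl]propyl (E)-2-methylbut-2-enoate (identical with 15) | C/C=C(\C)C(=O)OC[C@](O)(CO)c1cc(O[Si](C(C)C)(C(C)C)C(C)C)c(C)cc1OC
A7 | alternative 3 | tert-butyl({(2E,4S)-2-[2-methoxy-4-methyl-5-(triisopropylsilyloxy)phenyl]-4-(phenylselanyl)pent-2-en-1-yl}oxy)dimethylsilane | C[C@H]([Se]c1ccccc1)/C=C(/CO[Si](C)(C)C(C)(C)C)c1cc(O[Si](C(C)C)(C(C)C)C(C)C)c(C)cc1OC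
A8 | alternative 3 | (2R,3E)-1-(tert-butyldimethylsilyloxy)-2-[2-methoxy-4-methyl-5-(triisopropylsilyloxy)phenyl]pent-3-en-2-ol | C/C=C/[C@](O)(CO[Si](C)(C)C(C)(C)C)c1cc(O[Si](C(C)C)(C(C)C)C(C)C)c(C)cc1OC
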